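**Retrosynthetic overview**
- The strategy rests on ring A (C4a, C5, C6, C7, C8, C8a): oxygen sits on the alternate carbons C5, C7 and C8a and the acyl carbon C4 on C4a, the pattern of an acylphloroglucinol, that is, of a folded poly-β-carbonyl chain.
- Sulfates and the 4'-O-benzyl group are removed first; ring C is then opened at O1–C2 to an o-hydroxyaryl 1,3-diketone; ring A is opened at C4a–C5 (retro-Claisen) to a 3,5,7,9-tetraoxo ester that is stored as a 6-(4-aryl-2,4-dioxobutyl)-4-hydroxy-2-pyrone.
- The pyrone precursor comes from the C6-methyl dianion of triacetic acid lactone and the Weinreb amide of the ring B arylpropiolic acid; the resulting ynone is hydrated through its diethylamine adduct.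
- Ring order: pyrone and ring B are bought; ring A is formed by Claisen folding; ring C by acid cyclodehydration. The end game is sulfation of 7-OH and 3'-OH, then hydrogenolysis of the 4'-O-benzyl ether.

Key step: step 6

Assumption: the sulfated compounds are written, like the target formula, as neutral bis(hydrogen sulfates); in the flask they are handled as their salts, because free aryl hydrogen sulfates hydrolyse on concentration.

**Step 1**
Reactants: 1 4-(benzyloxy)-3-hydroxybenzaldehyde
Product: 2 4-(benzyloxy)-3-(methoxymethoxy)benzaldehyde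
Conditions: MOMCl, i-Pr2NEt, CH2Cl2, 0 °C to rt
Reagents that add atoms: chloromethyl methyl ether (MOMCl), COCCl
Why: O-alkylation of the phenol with the reactive α-chloro ether (MOM protection) should be clean, since the aldehyde and the benzyl ether are inert to the amine base.

**Step 2**
Reactants: 2 4-(benzyloxy)-3-(methoxymethoxy)benzaldehyde
Product: 3 1-(benzyloxy)-4-ethynyl-2-(methoxymethoxy)benzene
Conditions: dimethyl (1-diazo-2-oxopropyl)phosphonate, K2CO3, MeOH, 0 °C to rt
Reagents that add atoms: dimethyl (1-diazo-2-oxopropyl)phosphonate (Ohira–Bestmann reagent), CC(=O)C(=[N+]=[N-])P(=O)(OC)OC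
Why: Seyferth–Gilbert homologation in the Ohira–Bestmann form (methanolysis to the diazomethylphosphonate anion, olefination, loss of N2 and 1,2-shift) should turn the aryl aldehyde into the terminal alkyne under conditions that leave the MOM acetal and the benzyl ether alone.

**Step 3**
Reactants: 3 1-(benzyloxy)-4-ethynyl-2-(methoxymethoxy)benzene
Product: 5 3-[4-(benzyloxy)-3-(methoxymethoxy)phenyl]-N-methoxy-N-methylprop-2-ynamide, via lithium arylacetylide 4 (not isolated)
Conditions: n-BuLi (1.05 equiv), THF, −78 °C; cannulate into ClC(O)N(OMe)Me, THF, −78 to 0 °C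
Reagents that add atoms: N-methoxy-N-methylcarbamoyl chloride, CON(C)C(=O)Cl
Why: Deprotonation of the terminal alkyne is much faster than ortho-lithiation next to the MOM ether at −78 °C, and acylation of the lithium acetylide by the carbamoyl chloride (inverse addition, chloride in excess) is a known direct entry to alkynyl Weinreb amides.

**Step 4**
Reactants: 6 triacetic acid lactone (4-hydroxy-6-methyl-2H-pyran-2-one); 5 3-[4-(benzyloxy)-3-(methoxymethoxy)phenyl]-N-methoxy-N-methylprop-2-ynamide
Product: 9 6-{4-[4-(benzyloxy)-3-(methoxymethoxy)phenyl]-2-oxobut-3-yn-1-yl}-4-hydroxy-2H-pyran-2-one, via dilithio pyrone dianion 7 (not isolated), via lithium-chelated tetrahedral adduct 8 (not isolated)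
Conditions: 6 (1.3 equiv), LiN(i-Pr)2 (2.7 equiv), THF–DMPU, −78 °C; then 5, −78 to −40 °C; inverse quench into cold 1 M HCl
Reagents that add atoms: none
Why: The dianion of the lactone reacts at its last-formed C6-methyl carbanion, and 1,2-addition to the Weinreb amide (acylation of a dienolate, Weinreb ketone synthesis) stops at the chelated adduct, so the acidic ynone is released only in the acid quench, where the liberated N,O-dimethylhydroxylamine is protonated and cannot add to the ynone.

**Step 5**
Reactants: 9 6-{4-[4-(benzyloxy)-3-(methoxymethoxy)phenyl]-2-oxobut-3-yn-1-yl}-4-hydroxy-2H-pyran-2-one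
Product: 11 6-{4-[4-(benzyloxy)-3-(methoxymethoxy)phenyl]-2,4-dioxobutyl}-4-hydroxy-2H-pyran-2-one, via diethylamino enaminone 10 (not isolated)
Conditions: Et2NH (3 equiv), EtOH, 0 °C to rt; then 1 M aq. HCl, THF, 0 °C to rt, short contact
Reagents that add atoms: water, O
Why: Aza-Michael addition of the secondary amine to the ynone places nitrogen on the aryl-bearing carbon, and acid hydrolysis of the resulting vinylogous amide gives the 1,3-diketone, a known two-stage hydration of ynones; the first equivalent of amine is consumed as the salt of the acidic pyrone hydroxyl, and the enaminone geometry is of no consequence.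

**Step 6**
Reactants: 11 6-{4-[4-(benzyloxy)-3-(methoxymethoxy)phenyl]-2,4-dioxobutyl}-4-hydroxy-2H-pyran-2-one
Product: 13 1-[4-(benzyloxy)-3-(methoxymethoxy)phenyl]-3-(2,4,6-trihydroxyphenyl)propane-1,3-dione, via open-chain methyl tetraketo ester 12 (not isolated)
Conditions: Mg(OMe)2 (8 equiv), MeOH, reflux, Ar; then cold 1 M HCl
Reagents that add atoms: none
Why: Methoxide from Mg(OMe)2 adds to the lactone carbonyl of the pyrone and opens it to the magnesium-chelated methyl 3,5,7,9-tetraoxo ester 12; the carbanion at chain C6 (future C4a), flanked by the C5 and C7 carbonyls, attacks the ester carbon C1 (future C5), methoxide leaves and the cyclohexanetrione enolizes to the phloroglucinol. The closest known reaction is the Claisen cyclization of 6-(2-oxoalkyl)-4-hydroxy-2-pyrones and 3,5,7-triketo esters to acylphloroglucinols with Mg(OMe)2 or methanolic KOH, here run on a chain one ketone longer. Ring A closes in a 6-exo-trig Claisen (Dieckmann-type) mode and aromatization makes the closure irreversible. No stereocenter is formed. The step needs C-acylation at C6 to beat the aldol folds C2 to C7 (orsellinate type), C8 to C3 and C4 to C9 (the last also open to the unopened pyrone and leading to a 4-hydroxycoumarin). Anhydrous methanol keeps C1 an ester and not a carboxylate, the C7–C9 aroylacetyl unit is held as a magnesium enolate chelate so that neither C7 nor C9 is a good aldol acceptor, and C9 is further deactivated by its para-alkoxyaryl group.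

**Step 7**
Reactants: 13 1-[4-(benzyloxy)-3-(methoxymethoxy)phenyl]-3-(2,4,6-trihydroxyphenyl)propane-1,3-dione
Product: 15 2-[4-(benzyloxy)-3-hydroxyphenyl]-5,7-dihydroxy-4H-chromen-4-one (4'-O-benzylluteolin), via methoxymethyl flavone 14 (not isolated)
Conditions: conc. HCl (cat.), MeOH–THF, 55 °C
Reagents that add atoms: none
Why: Acid-catalysed cyclodehydration of the o-hydroxyaryl 1,3-diketone (the closing stage of a Baker–Venkataraman flavone synthesis: 6-exo-trig hemiketal, then loss of water) should close ring C as a single regioisomer because the two ortho hydroxyls of ring A are equivalent, and the same methanolic acid cleaves the MOM acetal while the benzyl ether survives.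

**Step 8**
Reactants: 15 2-[4-(benzyloxy)-3-hydroxyphenyl]-5,7-dihydroxy-4H-chromen-4-one
Product: 16 2-[4-(benzyloxy)-3-(sulfooxy)phenyl]-5-hydroxy-4-oxo-4H-chromen-7-yl hydrogen sulfate (4'-O-benzylluteolin 7,3'-bis(hydrogen sulfate), carried as the disodium salt)
Conditions: SO3·pyridine (3–4 equiv), pyridine, rt; aq. NaHCO3; reversed-phase chromatography
Reagents that add atoms: sulfur trioxide–pyridine complex, [O-]S(=O)(=O)[n+]1ccccc1
Why: O-Sulfation of phenols with the SO3–amine complex should take the 7-OH and the 3'-OH, whereas the 5-OH is tied up in the hydrogen-bonded chelate with the C4 carbonyl and is the least nucleophilic hydroxyl of a flavone.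

**Step 9**
Reactants: 16 2-[4-(benzyloxy)-3-(sulfooxy)phenyl]-5-hydroxy-4-oxo-4H-chromen-7-yl hydrogen sulfate
Product: 17 luteolin 7,3'-disulfate (5-hydroxy-2-[4-hydroxy-3-(sulfooxy)phenyl]-4-oxo-4H-chromen-7-yl hydrogen sulfate)
Conditions: H2 (1 atm), 10% Pd/C, MeOH–H2O, rt
Reagents that add atoms: none
Why: Hydrogenolysis of the benzyl aryl ether over Pd/C should free the 4'-OH, since aryl sulfate monoester salts are stable to neutral hydrogenation, do not poison the catalyst, and the flavone C2–C3 double bond is not reduced at 1 atm and rt.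

**Compound list**
1 | 4-(benzyloxy)-3-hydroxybenzaldehyde | O=Cc1ccc(OCc2ccccc2)c(O)c1 | starting material
2 | 4-(benzyloxy)-3-(methoxymethoxy)benzaldehyde | O=Cc1ccc(OCc2ccccc2)c(OCOC)c1 | intermediate
3 | 1-(benzyloxy)-4-ethynyl-2-(methoxymethoxy)benzene | C#Cc1ccc(OCc2ccccc2)c(OCOC)c1 | intermediate
4 | lithium [4-(benzyloxy)-3-(methoxymethoxy)phenyl]acetylide | [Li]C#Cc1ccc(OCc2ccccc2)c(OCOC)c1 | intermediate
5 | 3-[4-(benzyloxy)-3-(methoxymethoxy)phenyl]-N-methoxy-N-methylprop-2-ynamide | CON(C)C(=O)C#Cc1ccc(OCc2ccccc2)c(OCOC)c1 | intermediate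
6 | triacetic acid lactone (4-hydroxy-6-methyl-2H-pyran-2-one) | Cc1cc(O)cc(=O)o1 | starting material
7 | dilithio dianion of triacetic acid lactone (lithium 6-(lithiomethyl)-2-oxo-2H-pyran-4-olate) | [Li]Cc1cc(O[Li])cc(=O)o1 | intermediate
8 | dilithium salt of racemic 6-{4-[4-(benzyloxy)-3-(methoxymethoxy)phenyl]-2-hydroxy-2-[methoxy(methyl)amino]but-3-yn-1-yl}-4-hydroxy-2H-pyran-2-one | CON(C)C(O[Li])(Cc1cc(O[Li])cc(=O)o1)C#Cc1ccc(OCc2ccccc2)c(OCOC)c1 | intermediate
9 | 6-{4-[4-(benzyloxy)-3-(methoxymethoxy)phenyl]-2-oxobut-3-yn-1-yl}-4-hydroxy-2H-pyran-2-one | O=c1cc(O)cc(CC(=O)C#Cc2ccc(OCc3ccccc3)c(OCOC)c2)o1 | intermediate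
10 | 6-{(3E)-4-[4-(benzyloxy)-3-(methoxymethoxy)phenyl]-4-(diethylamino)-2-oxobut-3-en-1-yl}-4-hydroxy-2H-pyran-2-one | CCN(CC)/C(=C/C(=O)Cc1cc(O)cc(=O)o1)c1ccc(OCc2ccccc2)c(OCOC)c1 | intermediate
11 | 6-{4-[4-(benzyloxy)-3-(methoxymethoxy)phenyl]-2,4-dioxobutyl}-4-hydroxy-2H-pyran-2-one | O=c1cc(O)cc(CC(=O)CC(=O)c2ccc(OCc3ccccc3)c(OCOC)c2)o1 | intermediate
12 | methyl 9-[4-(benzyloxy)-3-(methoxymethoxy)phenyl]-3,5,7,9-tetraoxononanoate (present as its magnesium enolate chelate) | COC(=O)CC(=O)CC(=O)CC(=O)CC(=O)c1ccc(OCc2ccccc2)c(OCOC)c1 | intermediate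
13 | 1-[4-(benzyloxy)-3-(methoxymethoxy)phenyl]-3-(2,4,6-trihydroxyphenyl)propane-1,3-dione | O=C(CC(=O)c1c(O)cc(O)cc1O)c1ccc(OCc2ccccc2)c(OCOC)c1 | intermediate
14 | 2-[4-(benzyloxy)-3-(methoxymethoxy)phenyl]-5,7-dihydroxy-4H-chromen-4-one | O=c1cc(-c2ccc(OCc3ccccc3)c(OCOC)c2)oc2cc(O)cc(O)c12 | intermediate
15 | 2-[4-(benzyloxy)-3-hydroxyphenyl]-5,7-dihydroxy-4H-chromen-4-one (4'-O-benzylluteolin) | O=c1cc(-c2ccc(OCc3ccccc3)c(O)c2)oc2cc(O)cc(O)c12 | intermediate
16 | 2-[4-(benzyloxy)-3-(sulfooxy)phenyl]-5-hydroxy-4-oxo-4H-chromen-7-yl hydrogen sulfate | O=c1cc(-c2ccc(OCc3ccccc3)c(OS(=O)(=O)O)c2)oc2cc(OS(=O)(=O)O)cc(O)c12 | intermediate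
17 | luteolin 7,3'-disulfate | O=c1cc(-c2ccc(O)c(OS(=O)(=O)O)c2)oc2cc(OS(=O)(=O)O)cc(O)c12 | target

**Step count**
Total: 9 steps. Longest linear sequence: 9 steps (1 to 17); triacetic acid lactone 6 enters at step 4. The target has no stereocenter.

**Steps most likely to fail**

Step 6. The chain may fold by aldol condensation instead of Claisen acylation (C2 onto C7, C8 onto C3, or pyrone C5 onto the aryl ketone before the lactone opens), or the diketone side chain may be cleaved by retro-Claisen methanolysis. Fallback: set out from ynone 9, add diethylamine as in step 5 but isolate enaminone 10 without hydrolysis, and treat 10 with Mg(OMe)2 in methanol. Ring opening should give methyl (8E)-9-[4-(benzyloxy)-3-(methoxymethoxy)phenyl]-9-(diethylamino)-3,5,7-trioxonon-8-enoate F1, in which C7 is a vinylogous amide carbonyl and C8 and C9 are neither acidic nor electrophilic, so only the Claisen fold at C6 remains. This should give (2E)-3-[4-(benzyloxy)-3-(methoxymethoxy)phenyl]-3-(diethylamino)-1-(2,4,6-trihydroxyphenyl)prop-2-en-1-one F2. Methanolic HCl then closes ring C by addition of a ring A hydroxyl to the enaminone β-carbon and loss of diethylamine (the known enaminone route to chromones), passes through 14 and, after MOM cleavage, comes back to the route at 15.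

Step 4. The dienolate carbanion may add in conjugate fashion to the alkynyl amide, or the poorly soluble dianion may react sluggishly and be quenched by proton transfer. Fallback: set out from alkyne 3 and lactone 6. Acetylide 4 is formylated with DMF (quench into aqueous KH2PO4) to 3-[4-(benzyloxy)-3-(methoxymethoxy)phenyl]prop-2-ynal F3. Dianion 7 adds 1,2 to this aldehyde (the well-established aldol reaction of the lactone dianion) to give racemic 6-{4-[4-(benzyloxy)-3-(methoxymethoxy)phenyl]-2-hydroxybut-3-yn-1-yl}-4-hydroxy-2H-pyran-2-one F4. Oxidation of the propargylic alcohol with Dess–Martin periodinane comes back to the route at 9.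

Step 5. The pyrone anion formed by the amine may cyclize through C5 onto the ynone (6-endo) before the amine adds, or the acid needed for enaminone hydrolysis may remove the MOM group or rearrange the pyrone. Fallback: avoid the ynone and set out from lactone 6 and aldehyde 2. Dianion 7 is acetylated with N-methoxy-N-methylacetamide to 4-hydroxy-6-(2-oxopropyl)-2H-pyran-2-one F5. Aldehyde 2 is converted by oxidative esterification (I2, KOH, MeOH, 0 °C) into methyl 4-(benzyloxy)-3-(methoxymethoxy)benzoate F6. The trilithio trianion of F5 (excess LiN(i-Pr)2, THF) is aroylated at its terminal methyl carbanion by F6, a Hauser-type acylation of a β-diketone polyanion with a non-enolizable ester, and comes back to the route at 11.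

**Further compounds**
F1 | step 6 | methyl (8E)-9-[4-(benzyloxy)-3-(methoxymethoxy)phenyl]-9-(diethylamino)-3,5,7-trioxonon-8-enoate | COC(=O)CC(=O)CC(=O)CC(=O)/C=C(/N(CC)CC)c1ccc(OCc2ccccc2)c(OCOC)c1
F2 | step 6 | (2E)-3-[4-(benzyloxy)-3-(methoxymethoxy)phenyl]-3-(diethylamino)-1-(2,4,6-trihydroxyphenyl)prop-2-en-1-one | CCN(CC)/C(=C/C(=O)c1c(O)cc(O)cc1O)c1ccc(OCc2ccccc2)c(OCOC)c1
F3 | step 4 | 3-[4-(benzyloxy)-3-(methoxymethoxy)phenyl]prop-2-ynal | O=CC#Cc1ccc(OCc2ccccc2)c(OCOC)c1
F4 | step 4 | racemic 6-{4-[4-(benzyloxy)-3-(methoxymethoxy)phenyl]-2-hydroxybut-3-yn-1-yl}-4-hydroxy-2H-pyran-2-one | O=c1cc(O)cc(CC(O)C#Cc2ccc(OCc3ccccc3)c(OCOC)c2)o1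
F5 | step 5 | 4-hydroxy-6-(2-oxopropyl)-2H-pyran-2-one | CC(=O)Cc1cc(O)cc(=O)o1
F6 | step 5 | methyl 4-(benzyloxy)-3-(methoxymethoxy)benzoate | COC(=O)c1ccc(OCc2ccccc2)c(OCOC)c1
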